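The dihydropyran ring is disconnected at C2–C3 and C4–C4a, making C3–C4 a two-carbon alkene partner. The key step exploits the three adjacent oxygens on the benzo ring (O1 at C8a, the hydroxyls at C8 and C7): O1 and the C8 oxygen are first tied to the carbonyl carbon of (E,E)-farnesylacetone as a benzodioxole ketal. A confined chiral acid opens this temporary ring to an O-aryl oxocarbenium ion, which undergoes an enantioselective oxa-Povarov [4+2] annulation with phenyl vinyl sulfide at C4a, the only free position ortho to O1 and para to the C7 hydroxyl. Pyran ring and C2 stereocentre arise in one operation; radical desulfurisation at C4 finishes the target.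

Key step: step 3

Remark on the chemistry: C4 of compound 10 forms as an epimer mixture and is left undefined in its SMILES, because step 4 turns C4 into CH2. The target is 2S by CIP analysis of the given SMILES.

Step 1
Reactants: 1 (2E,6E)-farnesyl bromide; 2 ethyl acetoacetate
Product: 4 (5E,9E)-6,10,14-trimethylpentadeca-5,9,13-trien-2-one, via keto ester 3 (not isolated)
Conditions: 2 (1.5 equiv), NaH, THF, 0 °C, then 1, 0 °C to rt; then 2 M aq NaOH, MeOH, 60 °C; then 1 M HCl to pH 3, 50 °C
Reagents that add atoms: none
Why: Acetoacetic ester synthesis: the sodium enolate of 2 displaces the primary allylic bromide by SN2 without touching the E alkenes, and saponification with decarboxylation of the β-keto acid gives the methyl ketone, so the stereocentre of 3 is lost again and none remains.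

Step 2
Reactants: 4 (5E,9E)-farnesylacetone; 5 5-methylbenzene-1,2,3-triol (5-methylpyrogallol)
Product: 7 rac-2,6-dimethyl-2-[(3E,7E)-4,8,12-trimethyltrideca-3,7,11-trien-1-yl]-1,3-benzodioxol-4-ol, via dimethyl ketal 6 (not isolated)
Conditions: HC(OMe)3, MeOH, cat. PPTS, rt, then volatiles removed; 5 (1.5 equiv), cat. camphorsulfonic acid, toluene, 80 °C, MeOH distilled off, argon
Reagents that add atoms: trimethyl orthoformate, COC(OC)OC (its methoxy groups sit in 6 only and leave again as methanol)
Why: Acid-catalysed transketalisation: the dimethyl ketal ionises easily under mild acid and two adjacent phenol oxygens of the symmetric triol close the five-membered ketal (either adjacent pair gives the same compound), the ketal carbon forming as a racemate that step 3 erases.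

Step 3
Reactants: 7 benzodioxole ketal; 8 phenyl vinyl sulfide
Product: 10 (2S)-2,5-dimethyl-4-(phenylsulfanyl)-2-[(3E,7E)-4,8,12-trimethyltrideca-3,7,11-trien-1-yl]chromane-7,8-diol (C4 epimer mixture), via O-aryl oxocarbenium ion 9 (not isolated)
Conditions: 8 (3 equiv, slow addition), confined chiral Brønsted acid (5 mol %; the imidodiphosphorimidate built from two 3,3'-bis[3,5-bis(trifluoromethyl)phenyl]-1,1'-bi-2-naphthol units with N-trifluoromethylsulfonyl groups, the antipode that leads to 2S), toluene, 4 Å MS, −40 °C, argon
Reagents that add atoms: none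
Why: Proposed new method: the chiral acid protonates the ketal oxygen bound to C8 and opens the five-membered ring to the O-aryl oxocarbenium ion 9 (2-oxonia-diene C4a=C8a–O1+=C2); the CH2 terminus of 8 then adds to C2 (C2–C3 bond), the sulfur-stabilised cation at C4 is captured by C4a (C4–C4a bond), and loss of the C4a proton restores the arene and returns the acid. The closest known reaction types are the Lewis-acid oxa-Povarov annulation of O-aryl oxocarbenium ions with alkenes to racemic chromans, the chiral-phosphoric-acid Povarov reaction, and confined-acid ion-pair catalysis that distinguishes methyl from larger alkyl groups on ketone-derived oxocarbenium ions; new here are the ketone-derived benzodioxole precursor and the enantioselective variant. The dihydropyran ring closes in formal [4+2] mode (stepwise limit: intermolecular addition, then 6-exo-trig Friedel–Crafts closure onto the thionium carbon). The C2 stereocentre is under catalyst control: the liberated C8–OH hydrogen-bonds to the chiral anion next to O1, which should fix the ion pair, place methyl rather than the chain on the inner side of the oxonia-diene and shield one face; C4 forms without control and is erased in step 4. The step needs regioselective annulation at C4a, secured because C4a is the only unsubstituted carbon ortho to O1 and is para to the C7–OH, while opening of the other ketal C–O bond gives an ion whose ortho positions are both blocked and that can only reclose; the orientation of 8 follows from sulfur stabilising the cation at C4. Chemoselectivity over the three chain alkenes relies on fast, reversible O-protonation of the ketal against slow C-protonation of trisubstituted alkenes at −40 °C, and the oxocarbenium ion cannot be trapped by the nearest chain alkene without forming a four-membered ring or a secondary cation.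

Step 4
Reactants: 10 (2S)-4-(phenylsulfanyl)chromane-7,8-diol
Product: 11 (2S)-2,5-dimethyl-2-[(3E,7E)-4,8,12-trimethyltrideca-3,7,11-trien-1-yl]chromane-7,8-diol (target)
Conditions: Bu3SnH (3 equiv), AIBN (0.2 equiv), degassed toluene, 90 °C
Reagents that add atoms: none
Why: Radical-chain desulfurisation (tin hydride reduction): the tributyltin radical cleaves the weak benzylic C4–S bond and the benzylic radical is reduced by Bu3SnH faster than it adds to the remote chain alkenes, while C2 is not involved and keeps its S configuration.

Compound list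
1 | (2E,6E)-farnesyl bromide, (2E,6E)-1-bromo-3,7,11-trimethyldodeca-2,6,10-triene | CC(C)=CCC/C(C)=C/CC/C(C)=C/CBr | starting material
2 | ethyl acetoacetate | CCOC(=O)CC(C)=O | starting material
3 | ethyl (4E,8E)-2-acetyl-5,9,13-trimethyltetradeca-4,8,12-trienoate (racemic keto ester) | CC(C)=CCC/C(C)=C/CC/C(C)=C/CC(C(C)=O)C(=O)OCC | intermediate
4 | (5E,9E)-6,10,14-trimethylpentadeca-5,9,13-trien-2-one ((E,E)-farnesylacetone) | CC(C)=CCC/C(C)=C/CC/C(C)=C/CCC(C)=O | intermediate
5 | 5-methylbenzene-1,2,3-triol (5-methylpyrogallol) | Cc1cc(O)c(O)c(O)c1 | starting material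
6 | (5E,9E)-2,2-dimethoxy-6,10,14-trimethylpentadeca-5,9,13-triene (dimethyl ketal) | CC(C)=CCC/C(C)=C/CC/C(C)=C/CCC(C)(OC)OC | intermediate
7 | rac-2,6-dimethyl-2-[(3E,7E)-4,8,12-trimethyltrideca-3,7,11-trien-1-yl]-1,3-benzodioxol-4-ol | CC(C)=CCC/C(C)=C/CC/C(C)=C/CCC1(C)Oc2cc(C)cc(O)c2O1 | intermediate
8 | phenyl vinyl sulfide | C=CSc1ccccc1 | starting material
9 | (2,3-dihydroxy-5-methylphenyl)[(5E,9E)-6,10,14-trimethylpentadeca-5,9,13-trien-2-ylidene]oxonium (cation of the ion pair with the catalyst anion) | CC(C)=CCC/C(C)=C/CC/C(C)=C/CCC(C)=[O+]c1cc(C)cc(O)c1O | intermediate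
10 | (2S)-2,5-dimethyl-4-(phenylsulfanyl)-2-[(3E,7E)-4,8,12-trimethyltrideca-3,7,11-trien-1-yl]chromane-7,8-diol (C4 epimer mixture) | CC(C)=CCC/C(C)=C/CC/C(C)=C/CC[C@@]1(C)CC(Sc3ccccc3)c2c(C)cc(O)c(O)c2O1 | intermediate
11 | (2S)-2,5-dimethyl-2-[(3E,7E)-4,8,12-trimethyltrideca-3,7,11-trien-1-yl]chromane-7,8-diol | CC(C)=CCC/C(C)=C/CC/C(C)=C/CC[C@@]1(C)CCc2c(C)cc(O)c(O)c2O1 | target

Total step count: 4. Longest linear sequence: 4 steps (1 → 4 → 7 → 10 → 11).

Steps most likely to fail

Step 3 (Proposed new method). The chiral anion may discriminate poorly between methyl and the homofarnesyl chain at the oxocarbenium carbon, which would give low enantioselectivity. The acid may also oligomerise 8 or add it to the electron-rich arene. The thionium ion may be trapped at the C8 oxygen instead of at C4a. The product may lose thiophenol under the acid. The fallback uses known chemistry, sets out from 5 and comes back at 11. Triol 5 should be protected on two adjacent oxygens with tBu2Si(OTf)2 and 2,6-lutidine to give 2,2-di-tert-butyl-6-methyl-1,3,2-benzodioxasilol-4-ol F1. Commercial all-E geranylgeraniol with methyl chloroformate and pyridine should give methyl (2E,6E,10E)-3,7,11,15-tetramethylhexadeca-2,6,10,14-tetraen-1-yl carbonate F2. Palladium-catalysed asymmetric allylic O-alkylation of F1 with F2 should deliver the branched tertiary ether (S)-aryl 3,7,11,15-tetramethylhexadeca-1,6,10,14-tetraen-3-yl ether F3; the catalyst would be Pd2(dba)3·CHCl3 with the matching antipode of N,N'-(cyclohexane-1,2-diyl)bis[2-(diphenylphosphino)benzamide] in CH2Cl2, and the stereocentre is set by the ligand. Hydroboration of the vinyl group alone with 9-BBN and oxidation with NaBO3·4H2O should give the primary alcohol (3S)-3-aryloxy-3,7,11,15-tetramethylhexadeca-6,10,14-trien-1-ol F4. Tf2O with 2,6-di-tert-butylpyridine should close the pyran ring by intramolecular Friedel–Crafts alkylation at the free ortho carbon to give the silylene-protected (S)-chroman F5. HF·pyridine in THF should then release 11.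

Step 4. Chain transfer may be too slow, so that the benzylic radical cyclises onto the chain alkene, or C–S cleavage may stay incomplete. The fallback sets out from 10 and comes back at 11. It replaces the radical path by an ionic one that uses the C7 hydroxyl para to C4a. Degassed aqueous NaOH in ethanol should ionise the phenol and expel thiophenolate by 1,6-elimination to give the para-quinone methide (2S)-8-hydroxy-2,5-dimethyl-2-[(3E,7E)-4,8,12-trimethyltrideca-3,7,11-trien-1-yl]-2,3-dihydro-7H-chromen-7-one F6. NaBH4 present in the same flask should add hydride at C4 and restore the arene as 11.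

Step 2. Acid may cyclise the polyene or alkylate the very electron-rich triol, and 5 may oxidise in air. The fallback sets out from 1 and 5 and comes back at 7 without any Brønsted acid. Bromide 1 should be alkylated with 3-lithio-1-(trimethylsilyl)propyne (THF, −78 °C) to give trimethyl[(5E,9E)-6,10,14-trimethylpentadeca-5,9,13-trien-1-yn-1-yl]silane F7. K2CO3 in methanol should give the terminal alkyne (5E,9E)-6,10,14-trimethylpentadeca-5,9,13-trien-1-yne F8. Ru3(CO)12-catalysed double Markovnikov addition of two adjacent O–H bonds of 5 across the alkyne (toluene, 100 °C) should then give 7.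

Further compounds
F1 | step 3 | 2,2-di-tert-butyl-6-methyl-1,3,2-benzodioxasilol-4-ol | Cc1cc(O)c2O[Si](C(C)(C)C)(C(C)(C)C)Oc2c1
F2 | step 3 | methyl (2E,6E,10E)-3,7,11,15-tetramethylhexadeca-2,6,10,14-tetraen-1-yl carbonate | CC(C)=CCC/C(C)=C/CC/C(C)=C/CC/C(C)=C/COC(=O)OC
F3 | step 3 | 2,2-di-tert-butyl-6-methyl-4-{[(3S,6E,10E)-3,7,11,15-tetramethylhexadeca-1,6,10,14-tetraen-3-yl]oxy}-1,3,2-benzodioxasilole | CC(C)=CCC/C(C)=C/CC/C(C)=C/CC[C@@](C)(C=C)Oc1cc(C)cc2O[Si](C(C)(C)C)(C(C)(C)C)Oc12
F4 | step 3 | (3S,6E,10E)-3-[(2,2-di-tert-butyl-6-methyl-1,3,2-benzodioxasilol-4-yl)oxy]-3,7,11,15-tetramethylhexadeca-6,10,14-trien-1-ol | CC(C)=CCC/C(C)=C/CC/C(C)=C/CC[C@@](C)(CCO)Oc1cc(C)cc2O[Si](C(C)(C)C)(C(C)(C)C)Oc12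
F5 | step 3 | di-tert-butylsilylene ether of 11 (silicon bridging the C7 and C8 oxygens), 2S | CC(C)=CCC/C(C)=C/CC/C(C)=C/CC[C@@]1(C)CCc2c(C)cc3O[Si](C(C)(C)C)(C(C)(C)C)Oc3c2O1
F6 | step 4 | (2S)-8-hydroxy-2,5-dimethyl-2-[(3E,7E)-4,8,12-trimethyltrideca-3,7,11-trien-1-yl]-2,3-dihydro-7H-chromen-7-one (para-quinone methide) | CC(C)=CCC/C(C)=C/CC/C(C)=C/CC[C@@]1(C)CC=C2C(C)=CC(=O)C(O)=C2O1
F7 | step 2 | trimethyl[(5E,9E)-6,10,14-trimethylpentadeca-5,9,13-trien-1-yn-1-yl]silane | CC(C)=CCC/C(C)=C/CC/C(C)=C/CCC#C[Si](C)(C)C
F8 | step 2 | (5E,9E)-6,10,14-trimethylpentadeca-5,9,13-trien-1-yne | CC(C)=CCC/C(C)=C/CC/C(C)=C/CCC#C
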